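**Retrosynthetic overview**
- The tiglate is attached last to the macrocyclic C3 alcohol; that alcohol comes from ring-closing metathesis (C1=C10) of an acyclic butenolide, so the ten-membered carbocycle is the last ring formed. The ester must follow the metathesis because a homoallylic tiglate would close to a six-membered lactone instead.
- Key step: a ligand-controlled palladium oxidation of a (2Z,4E,6E)-trienoic acid makes both C–O bonds (C6–O of the lactone and C3–O), both stereocentres and the E-C4=C5 alkene at once, and closes the butenolide.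
- The trienoic acid comes from a γ-hydroxybutenolide by Horner–Wadsworth–Emmons olefination; the lactol ring locks the Z tetrasubstituted alkene and then opens.
- The γ-hydroxybutenolide comes from γ-oxidation of a butenolide made in one operation from but-2-yne-1,4-diol, a homoallyl Grignard reagent and CO2 (first, temporary formation of the five-membered ring).
- The phosphonate comes from isoprene monoxide and vinylmagnesium bromide.

Assumption: locants C1–C15 follow germacrane numbering (C3 = CH–O-tigloyl, C6 = lactone CH–O, C7=C11 = butenolide alkene, C12 = lactone carbonyl, C13 = CH2OAc); the SMILES is read as 3S,6R with a 1(10)Z and a 4E ring alkene and an E (tiglate) ester.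

**Step 1**
Reactants: 1 2-methyl-2-vinyloxirane (isoprene monoxide, racemic); 2 vinylmagnesium bromide
Product: 3 (2E)-2-methylhexa-2,5-dien-1-ol
Conditions: CuI (10 mol%), THF, −30 → 0 °C; then H2O
Reagents that add atoms: none
Why: Copper-catalysed SN2′ opening of the vinyl epoxide (allylic substitution) delivers the vinyl group to the terminal carbon and gives the E trisubstituted allylic alcohol (about 9:1 E:Z expected, minor isomer removed by chromatography).

**Step 2**
Reactants: 3 (2E)-2-methylhexa-2,5-dien-1-ol
Product: 4 diethyl [(2E)-2-methylhexa-2,5-dien-1-yl]phosphonate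
Conditions: P(OEt)3 (3 equiv), ZnI2 (1.5 equiv), THF, reflux
Reagents that add atoms: triethyl phosphite, CCOP(OCC)OCC
Why: Zinc iodide-mediated direct phosphonylation of a primary allylic alcohol (Michaelis–Arbuzov-type rearrangement of the mixed phosphite) takes place at the primary carbon with retention of the E geometry.

**Step 3**
Reactants: 5 but-2-yne-1,4-diol; 6 4-bromo-2-methylbut-1-ene (3.3 equiv)
Product: 9 3-(hydroxymethyl)-4-(3-methylbut-3-en-1-yl)furan-2(5H)-one, via Grignard reagent 7 (not isolated), via alkenylmagnesium alkoxide 8 (not isolated)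
Conditions: Mg, THF, 45 °C; then 5, CuI (10 mol%), THF–toluene, 65 °C; CO2 (1 atm), −20 → 23 °C; 2 M HCl
Reagents that add atoms: carbon dioxide, O=C=O
Why: Copper-catalysed anti-carbomagnesiation of the propargylic dialkoxide (symmetric alkyne, so no regiochemical issue) gives a chelated alkenylmagnesium whose carboxylation places CO2H cis to one CH2OH, and acidification lactonizes it to the butenolide (Grignard carbometalation–carboxylation–lactonization).

**Step 4**
Reactants: 9 3-(hydroxymethyl)-4-(3-methylbut-3-en-1-yl)furan-2(5H)-one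
Product: 11 5-hydroxy-3-(hydroxymethyl)-4-(3-methylbut-3-en-1-yl)furan-2(5H)-one (racemic lactol), via bis(triethylsilyl) furan 10 (not isolated)
Conditions: Et3SiOTf (2.2 equiv), Et3N (2.5 equiv), CH2Cl2, 0 °C; pentane, filter, concentrate; dimethyldioxirane (1.05 equiv), acetone–CH2Cl2, −78 °C; then 0.5 M HCl, THF, 0 °C
Reagents that add atoms: dimethyldioxirane, CC1(C)OO1
Why: Soft enolization gives the 2-silyloxyfuran, which dimethyldioxirane oxidizes at C5 (Rubottom-type oxidation) to the silyl (Z)-4-oxo-2-enoate that hydrolyses to the γ-hydroxybutenolide; the new lactol carbon is racemic and becomes sp2 in step 5.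

**Step 5**
Reactants: 11 5-hydroxy-3-(hydroxymethyl)-4-(3-methylbut-3-en-1-yl)furan-2(5H)-one; 4 diethyl [(2E)-2-methylhexa-2,5-dien-1-yl]phosphonate
Product: 13 (2Z,4E,6E)-2-(acetoxymethyl)-6-methyl-3-(3-methylbut-3-en-1-yl)deca-2,4,6,9-tetraenoic acid, via dilithium hydroxy-acid salt 12 (not isolated)
Conditions: LiN(SiMe3)2 (3.3 equiv in all), THF–DMPU, −78 → 23 °C; then Ac2O (4 equiv), 0 °C; aq. NaHCO3, then 1 M HCl to pH 3–4
Reagents that add atoms: acetic anhydride, CC(=O)OC(C)=O
Why: Horner–Wadsworth–Emmons olefination of the ring-opened (Z)-4-oxo-enoate (the lactol ring has locked the 2Z geometry) with the allylic phosphonate anion gives the new E alkene, and the primary lithium alkoxide is acetylated in the same flask while the mixed anhydride at the carboxyl group is hydrolysed on work-up.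

**Step 6**
Reactants: 13 (2Z,4E,6E)-2-(acetoxymethyl)-6-methyl-3-(3-methylbut-3-en-1-yl)deca-2,4,6,9-tetraenoic acid
Product: 15 [(5R)-5-[(1E,3S)-3-hydroxy-2-methylhexa-1,5-dien-1-yl]-4-(3-methylbut-3-en-1-yl)-2-oxo-2,5-dihydrofuran-3-yl]methyl acetate, via C3 trifluoroacetate 14 (not isolated)
Conditions: Pd(O2CCF3)2 (10 mol%), i-Pr-SPRIX (spiro bis(isoxazoline) ligand, one enantiomer, 12 mol%), 1,4-benzoquinone (1.5 equiv), CF3CO2Li (3 equiv), CF3CO2H (1.2 equiv, slow addition), acetone, 0 °C; then aq. NaHCO3, THF, 0 °C
Reagents that add atoms: trifluoroacetic acid, OC(=O)C(F)(F)F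
Why: Proposed new method: enantioselective divalent-palladium-catalysed oxidative 1,4-hydroxylactonization of an acyclic (E,E)-dienoic acid, in which the chiral N,N-ligated palladium binds the C5=C6 alkene, the cis carboxylate attacks the Re face of C6 anti to palladium (5-exo) to give a syn,syn η3-allyl over C5–C4–C3, trifluoroacetate then attacks the Si face of C3 anti to palladium (outer sphere, because the bidentate ligand leaves no site for inner-sphere delivery), benzoquinone reoxidizes zerovalent palladium and bicarbonate hydrolyses the trifluoroacetate, so both oxygens enter on the same diene face, which ties 3S to 6R once the ligand has chosen the C6 face and gives the E-C4=C5 alkene; the closest known reaction type is the racemic palladium/benzoquinone 1,4-oxylactonization and 1,4-acetoxy-trifluoroacetoxylation of conjugated dienes (Bäckvall oxidation) together with SPRIX–palladium enantioselective Wacker-type cyclizations.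

**Step 7**
Reactants: 15 [(5R)-5-[(1E,3S)-3-hydroxy-2-methylhexa-1,5-dien-1-yl]-4-(3-methylbut-3-en-1-yl)-2-oxo-2,5-dihydrofuran-3-yl]methyl acetate
Product: 16 (3S,6R)-13-acetoxy-3-hydroxygermacra-1(10)Z,4E,7(11)-trien-12,6-olide
Conditions: second-generation Hoveyda–Grubbs catalyst RuCl2(H2IMes)(=CH-C6H4-2-O-i-Pr) (10 mol%, two portions), toluene (1 mM), 60 °C, argon sparge
Reagents that add atoms: none
Why: Ring-closing metathesis between the allyl and isopropenyl termini releases ethene, and the trisubstituted C1=C10 alkene is expected as the Z isomer because the ten-membered ring that already holds the E-C4=C5 alkene and the fused lactone is least strained with a cis bond there.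

**Step 8**
Reactants: 16 (3S,6R)-13-acetoxy-3-hydroxygermacra-1(10)Z,4E,7(11)-trien-12,6-olide; 17 (2E)-2-methylbut-2-enoyl chloride (tigloyl chloride)
Product: 18 (3S,6R)-13-acetoxy-3-[(2E)-2-methylbut-2-enoyloxy]germacra-1(10)Z,4E,7(11)-trien-12,6-olide (CNP0198881.1)
Conditions: 17 (1.5 equiv), pyridine, DMAP (10 mol%), CH2Cl2, 0 °C
Reagents that add atoms: none
Why: DMAP-catalysed acylation (nucleophilic catalysis) of the secondary allylic alcohol proceeds with retention at C3, and the weakly basic, cold conditions leave the acidic C6 proton and the allylic acetate untouched.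

**Compound list**
1 | 2-methyl-2-vinyloxirane (isoprene monoxide, racemic) | CC1(CO1)C=C | starting material
2 | vinylmagnesium bromide | C=C[Mg]Br | starting material
3 | (2E)-2-methylhexa-2,5-dien-1-ol | OC/C(C)=C/CC=C | intermediate
4 | diethyl [(2E)-2-methylhexa-2,5-dien-1-yl]phosphonate | CCOP(=O)(OCC)C/C(C)=C/CC=C | intermediate
5 | but-2-yne-1,4-diol | OCC#CCO | starting material
6 | 4-bromo-2-methylbut-1-ene | C=C(C)CCBr | starting material
7 | (3-methylbut-3-en-1-yl)magnesium bromide | C=C(C)CC[Mg]Br | intermediate
8 | bromomagnesium alkenyl species from anti-carbomagnesiation (alkyl group trans to C–Mg; both alkoxides as OMgBr) | C=C(C)CC/C(CO[Mg]Br)=C(\CO[Mg]Br)[Mg]Br | intermediate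
9 | 3-(hydroxymethyl)-4-(3-methylbut-3-en-1-yl)furan-2(5H)-one | OCC1=C(CCC(C)=C)COC1=O | intermediate
10 | triethyl{[4-(3-methylbut-3-en-1-yl)-3-{[(triethylsilyl)oxy]methyl}furan-2-yl]oxy}silane | CC[Si](CC)(CC)OCc1c(CCC(C)=C)coc1O[Si](CC)(CC)CC | intermediate
11 | 5-hydroxy-3-(hydroxymethyl)-4-(3-methylbut-3-en-1-yl)furan-2(5H)-one (racemic lactol) | OCC1=C(CCC(C)=C)C(O)OC1=O | intermediate
12 | dilithium (2Z,4E,6E)-6-methyl-3-(3-methylbut-3-en-1-yl)-2-(oxidomethyl)deca-2,4,6,9-tetraenoate | [Li+].[Li+].[O-]C(=O)/C(C[O-])=C(CCC(C)=C)\C=C\C(C)=C\CC=C | intermediate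
13 | (2Z,4E,6E)-2-(acetoxymethyl)-6-methyl-3-(3-methylbut-3-en-1-yl)deca-2,4,6,9-tetraenoic acid | OC(=O)/C(COC(C)=O)=C(CCC(C)=C)\C=C\C(C)=C\CC=C | intermediate
14 | (1E,3S)-1-[(2R)-4-(acetoxymethyl)-3-(3-methylbut-3-en-1-yl)-5-oxo-2,5-dihydrofuran-2-yl]-2-methylhexa-1,5-dien-3-yl trifluoroacetate | FC(F)(F)C(=O)O[C@@H](CC=C)/C(C)=C/[C@H]1OC(=O)C(COC(C)=O)=C1CCC(C)=C | intermediate
15 | [(5R)-5-[(1E,3S)-3-hydroxy-2-methylhexa-1,5-dien-1-yl]-4-(3-methylbut-3-en-1-yl)-2-oxo-2,5-dihydrofuran-3-yl]methyl acetate | O[C@@H](CC=C)/C(C)=C/[C@H]1OC(=O)C(COC(C)=O)=C1CCC(C)=C | intermediate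
16 | (3S,6R)-13-acetoxy-3-hydroxygermacra-1(10)Z,4E,7(11)-trien-12,6-olide | O[C@H]1C/C=C(/C)CCC2=C(COC(C)=O)C(=O)O[C@@H]2/C=C/1C | intermediate
17 | (2E)-2-methylbut-2-enoyl chloride (tigloyl chloride) | C/C=C(\C)C(Cl)=O | starting material
18 | (3S,6R)-13-acetoxy-3-[(2E)-2-methylbut-2-enoyloxy]germacra-1(10)Z,4E,7(11)-trien-12,6-olide | C/C=C(\C)C(=O)O[C@H]1C/C=C(/C)CCC2=C(COC(C)=O)C(=O)O[C@@H]2/C=C/1C | target

**Step count**
Total steps: 8. Longest linear sequence: 6 (steps 3 to 8, from but-2-yne-1,4-diol).

**Steps most likely to fail**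

Step 6 (the proposed new method). The risks are:
- insufficient enantiocontrol by the ligand;
- inner-sphere (syn) delivery of trifluoroacetate, which would give the C3 epimer;
- syn/anti isomerization of the 2-methyl-substituted allyl, which would erode the E geometry;
- acid-promoted background cyclization of the trienoic acid.

The fallback uses known chemistry, sets out from 13 and comes back at 15. Acid 13 is epoxidized at the distal, most electron-rich trisubstituted C3=C4 alkene by Shi asymmetric epoxidation, using the L-fructose-derived Shi ketone (1,2:4,5-di-O-isopropylidene-β-L-erythro-2,3-hexodiulo-2,6-pyranose), Oxone (2KHSO5·KHSO4·K2SO4) and a K2CO3 buffer in MeCN–dimethoxymethane–water at 0 °C. This gives (2Z,4E)-2-(acetoxymethyl)-5-[(2S,3S)-2-methyl-3-(prop-2-en-1-yl)oxiran-2-yl]-3-(3-methylbut-3-en-1-yl)penta-2,4-dienoic acid F1. After careful acidification, crude F1 is treated with Pd(PPh3)4 (zerovalent palladium, 5 mol%) in THF at 0 °C. Ionization of the allylic C4–O bond anti to the epoxide oxygen, then attack of the cis carboxylate on C6 anti to palladium (double inversion, net 1,4-syn), gives 15 with the same 3S,6R relationship and the E alkene.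

Step 7 (ring-closing metathesis). A trisubstituted alkene must form in a strained ten-membered ring, so oligomers or an E/Z mixture are possible.

Step 3 (carbomagnesiation and carboxylation). Primary alkyl Grignard reagents with β-hydrogens are the least reactive class in this addition, three equivalents are consumed, and the chelated alkenylmagnesium must still be carboxylated. The fallback replaces carbometalation by cross-coupling and carbonylation; it sets out from 5 and 6 and comes back at 9.
- Diol 5 is brominated (Br2, CH2Cl2, 0 °C, anti addition) to (2E)-2,3-dibromobut-2-ene-1,4-diol F2.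
- Bromide 6 is converted with zinc dust and LiCl in THF into (3-methylbut-3-en-1-yl)zinc bromide F3.
- Negishi mono-coupling of F2 with F3 (PdCl2(dppf), THF, 40 °C) gives (2Z)-2-bromo-3-(3-methylbut-3-en-1-yl)but-2-ene-1,4-diol F4, in which the remaining C–Br bond is cis to the CH2OH on the alkylated carbon.
- Palladium-catalysed cyclocarbonylation of F4 (Pd(PPh3)4, CO 1 atm, K2CO3, THF, 60 °C) closes the butenolide and gives 9.

**Further compounds**
F1 | step 6 | (2Z,4E)-2-(acetoxymethyl)-5-[(2S,3S)-2-methyl-3-(prop-2-en-1-yl)oxiran-2-yl]-3-(3-methylbut-3-en-1-yl)penta-2,4-dienoic acid | OC(=O)/C(COC(C)=O)=C(CCC(C)=C)\C=C\[C@]1(C)O[C@H]1CC=C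
F2 | step 3 | (2E)-2,3-dibromobut-2-ene-1,4-diol | OC/C(Br)=C(\Br)CO
F3 | step 3 | (3-methylbut-3-en-1-yl)zinc bromide | C=C(C)CC[Zn]Br
F4 | step 3 | (2Z)-2-bromo-3-(3-methylbut-3-en-1-yl)but-2-ene-1,4-diol | OC/C(Br)=C(CO)\CCC(C)=C
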